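**Plan**
Locants: the bicycle is C1(CH3)–C2(H)–C3(CH3)2–C4(H)–C5H2–C6H2 with bridge O7 between C1 and C4. The side chain runs from C1' (benzylic) to C5' (on C2).
Cuts, in retrosynthetic order: the two O–CH3 bonds; C1'–C2' and C3'–CH3 (methylalumination of a terminal alkyne, then benzyl–alkenyl coupling); C5'–C2 (C2 radical plus methyl vinyl ketone); C1–O7 and C2–I (iodoetherification); C4–H (ketone reduction); the two C3–CH3 bonds.
Forward order: the carbocycle C1–C6 comes from 4-methylanisole. O7 then closes the tetrahydrofuran ring O7–C1–C6–C5–C4 across it, the chain is joined at C2, and the E-olefin and the arene are added in one operation.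
Enabling feature: C2 lies between the fully substituted C1 and C3, so it has no β-hydrogen and is closed to SN2 or enolate chemistry, yet it readily gives a planar radical. O7 is a bare one-atom bridge, so the exo face of C2 is open, while the C5–C6 bridge and the endo methyl on C3 wall off the endo face.
Stereochemistry: C4 comes from a CBS reduction, and C1 follows from C4 because O7 can bridge only one face. C2 is erased and rewritten in the key step, which turns the endo iodide (or any epimer mixture) into the exo C–C bond. The E-olefin comes from syn-carboalumination and a retentive coupling.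

Key step: step 5

Assumption: the SMILES is read with the C2 side chain exo (syn to O7), that is (1R,2S,4S) in the bicycle; all stereochemical arguments below rest on this reading.

Step 1
Reactants: 1 4-methylanisole
Product: 3 4-methylcyclohex-3-en-1-one, via 1-methoxy-4-methylcyclohexa-1,4-diene 2 (not isolated)
Conditions: Li (3 equiv), t-BuOH, NH3(l)/THF, −78 to −33 °C; NH4Cl, NH3 off; (CO2H)2 (cat.), H2O/THF, rt
Reagents that add atoms: water, O
Why: Birch reduction of an anisole keeps the two donor-bearing carbons on the remaining double bonds, and mild enol ether hydrolysis with oxalic acid frees the β,γ-unsaturated ketone; no stereocentre is formed.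

Step 2
Reactants: 3 4-methylcyclohex-3-en-1-one
Product: 5 2,2,4-trimethylcyclohex-3-en-1-one, via 2,4-dimethylcyclohex-3-en-1-one 4 (not isolated)
Conditions: KOt-Bu (2.3 equiv), MeI (2.6 equiv), t-BuOH/THF, 0 °C to rt
Reagents that add atoms: iodomethane, CI
Why: This is a deconjugative α,α-dialkylation in which the doubly activated (α and allylic) C–H gives the extended dienolate, which is methylated twice at its α-carbon; any conjugated isomer of 3 feeds the same dienolate, and the transient stereocentre of 4 vanishes in 5.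

Step 3
Reactants: 5 2,2,4-trimethylcyclohex-3-en-1-one
Product: 6 (S)-2,2,4-trimethylcyclohex-3-en-1-ol
Conditions: (R)-2-methyl-CBS-oxazaborolidine (10 mol %), BH3·SMe2 (0.7 equiv), THF, −20 °C; MeOH
Reagents that add atoms: none
Why: In this Corey–Bakshi–Shibata reduction the catalyst tells the quaternary flank (large) from the CH2 flank (small), so the (R)-catalyst should give the (S)-carbinol that becomes C4, and the catalysed ketone reduction is far faster than hydroboration of the hindered trisubstituted alkene.

Step 4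
Reactants: 6 (S)-2,2,4-trimethylcyclohex-3-en-1-ol
Product: 7 (1R,2R,4S)-2-iodo-1,3,3-trimethyl-7-oxabicyclo[2.2.1]heptane (iodine endo)
Conditions: NIS (1.2 equiv), MeCN, 0 °C to rt, dark
Reagents that add atoms: N-iodosuccinimide, O=C1CCC(=O)N1I
Why: In this transannular Markovnikov iodoetherification (5-exo for the new tetrahydrofuran ring) the iodonium ion forms anti to the hydroxyl, which attacks the tertiary carbon from its own face, so C1 is dictated by C4, iodine ends up endo by anti addition, and 7 cannot lose HI for lack of a β-hydrogen.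

Step 5
Reactants: 7 (1R,2R,4S)-2-iodo-1,3,3-trimethyl-7-oxabicyclo[2.2.1]heptane; 8 methyl vinyl ketone
Product: 10 4-[(1R,2S,4S)-1,3,3-trimethyl-7-oxabicyclo[2.2.1]heptan-2-yl]butan-2-one (chain exo), via oxabicycloheptan-2-yl radical 9 (not isolated)
Conditions: (Me3Si)3SiH (1.3 equiv), AIBN (0.2 equiv), 8 (5 equiv), PhMe (0.1 M), 80 °C
Reagents that add atoms: none
Why: The silyl radical abstracts iodine from 7 to give the planar secondary radical 9, which adds through its exo face to the CH2 terminus of 8, and the α-keto radical then takes hydrogen from (Me3Si)3SiH to carry the chain (Giese reaction, the reductive radical conjugate addition of an alkyl iodide). No ring is closed, and the bicycle from step 4 passes through intact because a β-alkoxyalkyl radical does not expel an alkoxyl radical at a competitive rate and C2 has no β-hydrogen to lose. The only new stereocentre, C2, is controlled by the bicycle: approach syn to the bare O7 bridge is open, whereas endo approach meets the C5–C6 bridge and the endo methyl on C3, the same bias that steers reagents to the exo face of norbornyl and fenchone-type systems. Because 9 has lost the configuration of the C–I carbon, the endo iodide (or any exo/endo mixture) converges on the exo product, so the configuration forced by anti iodoetherification is corrected here. The step needs addition to win over direct reduction and over telomerisation. The nucleophilic, crowded radical meets only the unhindered terminus of an electron-poor alkene used in excess, the slow hydrogen donor spares 9, and the electrophilic adduct radical prefers the hydridic Si–H to a second enone.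

Step 6
Reactants: 10 4-[(1R,2S,4S)-1,3,3-trimethyl-7-oxabicyclo[2.2.1]heptan-2-yl]butan-2-one
Product: 12 (1R,2S,4S)-2-(but-3-yn-1-yl)-1,3,3-trimethyl-7-oxabicyclo[2.2.1]heptane, via enol diethyl phosphate 11 (not isolated)
Conditions: LDA (1.1 equiv), THF, −78 °C; ClP(O)(OEt)2 (1.15 equiv), −78 °C to rt; LDA (2.3 equiv), −78 °C to rt; H2O
Reagents that add atoms: diethyl chlorophosphate, CCOP(=O)(Cl)OCC (its phosphoryl group is carried only by 11)
Why: Kinetic deprotonation at the methyl group, O-phosphorylation and base-induced elimination of diethyl phosphate turn a methyl ketone into the terminal alkyne (enol phosphate elimination), and no stereocentre lies α to the carbonyl.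

Step 7
Reactants: 12 (1R,2S,4S)-2-(but-3-yn-1-yl)-1,3,3-trimethyl-7-oxabicyclo[2.2.1]heptane; 13 methyl 3-(bromomethyl)-4-methoxybenzoate
Product: 15 methyl 4-methoxy-3-{(2E)-3-methyl-5-[(1R,2S,4S)-1,3,3-trimethyl-7-oxabicyclo[2.2.1]heptan-2-yl]pent-2-en-1-yl}benzoate, via alkenyldimethylalane 14 (not isolated)
Conditions: Me3Al (2.5 equiv), Cp2ZrCl2 (0.25 equiv), CH2Cl2, 0 °C to rt; volatiles and excess Me3Al off; 13, Pd(PPh3)4 (5 mol %), THF, rt
Reagents that add atoms: trimethylaluminium, C[Al](C)C
Why: Zirconium-catalysed syn-carboalumination (Negishi carboalumination) puts CH3 on the internal and aluminium on the terminal alkyne carbon on the same side, and the palladium-catalysed alkenylalane–benzyl bromide cross-coupling proceeds with retention, which fixes the E-olefin.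

Step 8
Reactants: 15 methyl 4-methoxy-3-{(2E)-3-methyl-5-[(1R,2S,4S)-1,3,3-trimethyl-7-oxabicyclo[2.2.1]heptan-2-yl]pent-2-en-1-yl}benzoate
Product: 16 4-hydroxy-3-{(2E)-3-methyl-5-[(1R,2S,4S)-1,3,3-trimethyl-7-oxabicyclo[2.2.1]heptan-2-yl]pent-2-en-1-yl}benzoic acid
Conditions: NaSEt (8 equiv), DMF, 130 °C, Ar; 1 M HCl, 0 °C, to pH 3
Reagents that add atoms: none
Why: Thiolate SN2 dealkylation at both O-methyl carbons frees carboxylate and phenoxide in one non-acidic operation, which spares the trisubstituted olefin (no chroman formation) and the bicyclic ether, whose C–O carbons are closed to SN2 attack.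

**Compound list**
1 | 4-methylanisole | COc1ccc(C)cc1 | starting material
2 | 1-methoxy-4-methylcyclohexa-1,4-diene | COC1=CCC(C)=CC1 | intermediate
3 | 4-methylcyclohex-3-en-1-one | CC1=CCC(=O)CC1 | intermediate
4 | 2,4-dimethylcyclohex-3-en-1-one (racemic) | CC1=CC(C)C(=O)CC1 | intermediate
5 | 2,2,4-trimethylcyclohex-3-en-1-one | CC1=CC(C)(C)C(=O)CC1 | intermediate
6 | (S)-2,2,4-trimethylcyclohex-3-en-1-ol | CC1=CC(C)(C)[C@@H](O)CC1 | intermediate
7 | (1R,2R,4S)-2-iodo-1,3,3-trimethyl-7-oxabicyclo[2.2.1]heptane (endo iodide) | I[C@@H]1C(C)(C)[C@@H]2CC[C@@]1(C)O2 | intermediate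
8 | methyl vinyl ketone (but-3-en-2-one) | C=CC(C)=O | starting material
9 | 1,3,3-trimethyl-7-oxabicyclo[2.2.1]heptan-2-yl radical (C1 and C4 as in 7, C2 planar) | [CH]1C(C)(C)[C@@H]2CC[C@@]1(C)O2 | intermediate
10 | 4-[(1R,2S,4S)-1,3,3-trimethyl-7-oxabicyclo[2.2.1]heptan-2-yl]butan-2-one (chain exo) | CC(=O)CC[C@H]1C(C)(C)[C@@H]2CC[C@@]1(C)O2 | intermediate
11 | diethyl 4-[(1R,2S,4S)-1,3,3-trimethyl-7-oxabicyclo[2.2.1]heptan-2-yl]but-1-en-2-yl phosphate | C=C(OP(=O)(OCC)OCC)CC[C@H]1C(C)(C)[C@@H]2CC[C@@]1(C)O2 | intermediate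
12 | (1R,2S,4S)-2-(but-3-yn-1-yl)-1,3,3-trimethyl-7-oxabicyclo[2.2.1]heptane | C#CCC[C@H]1C(C)(C)[C@@H]2CC[C@@]1(C)O2 | intermediate
13 | methyl 3-(bromomethyl)-4-methoxybenzoate | COC(=O)c1ccc(OC)c(CBr)c1 | starting material
14 | dimethyl{(1E)-2-methyl-4-[(1R,2S,4S)-1,3,3-trimethyl-7-oxabicyclo[2.2.1]heptan-2-yl]but-1-en-1-yl}alane | C/C(=C\[Al](C)C)CC[C@H]1C(C)(C)[C@@H]2CC[C@@]1(C)O2 | intermediate
15 | methyl 4-methoxy-3-{(2E)-3-methyl-5-[(1R,2S,4S)-1,3,3-trimethyl-7-oxabicyclo[2.2.1]heptan-2-yl]pent-2-en-1-yl}benzoate | C/C(=C\Cc1cc(C(=O)OC)ccc1OC)CC[C@H]1C(C)(C)[C@@H]2CC[C@@]1(C)O2 | intermediate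
16 | 4-hydroxy-3-{(2E)-3-methyl-5-[(1R,2S,4S)-1,3,3-trimethyl-7-oxabicyclo[2.2.1]heptan-2-yl]pent-2-en-1-yl}benzoic acid | C/C(=C\Cc1cc(C(=O)O)ccc1O)CC[C@H]1C(C)(C)[C@@H]2CC[C@@]1(C)O2 | target

Total step count: 8. Longest linear sequence: 8 steps (1 to 16).

**Steps most likely to fail**

Step 5. Hydrogen transfer to the crowded radical before it adds, or chain growth of the enone, may outrun the wanted addition. The fallback sets out from 7 and leaves out the hydride source altogether. Keck allyl transfer (allyltributylstannane, AIBN, PhH, 80 °C) should give, again through the exo face, (1R,2S,4S)-2-allyl-1,3,3-trimethyl-7-oxabicyclo[2.2.1]heptane F1. 9-BBN in THF adds to the terminal alkene to give the B-alkyl-9-borabicyclo[3.3.1]nonane F2. NaOH/H2O2 oxidises this to 3-[(1R,2S,4S)-1,3,3-trimethyl-7-oxabicyclo[2.2.1]heptan-2-yl]propan-1-ol F3. Dess–Martin periodinane in CH2Cl2 gives 3-[(1R,2S,4S)-1,3,3-trimethyl-7-oxabicyclo[2.2.1]heptan-2-yl]propanal F4. Ohira–Bestmann homologation (dimethyl (1-diazo-2-oxopropyl)phosphonate, K2CO3, MeOH) comes back to the route at 12.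

Step 4. The transannular closure needs a boat-like arrangement with an axial hydroxyl, and it may lose to proton loss from the iodonium ion or to reversal. The fallback sets out from 6 and puts oxygen instead of iodine on C2. Hydroxyl-directed epoxidation (VO(acac)2, t-BuOOH, PhMe) should give the syn epoxy alcohol (1S,3S,6R)-2,2,6-trimethyl-7-oxabicyclo[4.1.0]heptan-3-ol F5. Catalytic p-TsOH in CH2Cl2 ionises the tertiary C–O bond, and the ring hydroxyl closes the bridge to give (1R,2S,4S)-1,3,3-trimethyl-7-oxabicyclo[2.2.1]heptan-2-ol F6 (exo alcohol). PhOC(S)Cl, pyridine and DMAP give the O-phenyl thionocarbonate F7. F7 takes the place of 7 under the conditions of step 5, gives the same radical 9, and comes back to the route at 10.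

Step 7. Methyl transfer from residual alane to the benzylic bromide or the ester, homocoupling of 13, or slow aluminium-to-palladium transmetalation may erode the coupling. The fallback sets out from 12 and reverses the polarity of the two partners. The alane 14 is made as before and quenched with I2 in THF at −30 °C to give (1R,2S,4S)-2-[(3E)-4-iodo-3-methylbut-3-en-1-yl]-1,3,3-trimethyl-7-oxabicyclo[2.2.1]heptane F8. Separately, 13 is converted with Zn dust and LiCl in THF into [2-methoxy-5-(methoxycarbonyl)benzyl]zinc bromide F9. Negishi coupling of the two (Pd(OAc)2, SPhos, THF, rt) comes back to the route at 15.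

**Further compounds**
F1 | step 5 | (1R,2S,4S)-2-allyl-1,3,3-trimethyl-7-oxabicyclo[2.2.1]heptane | C=CC[C@H]1C(C)(C)[C@@H]2CC[C@@]1(C)O2
F2 | step 5 | 9-{3-[(1R,2S,4S)-1,3,3-trimethyl-7-oxabicyclo[2.2.1]heptan-2-yl]propyl}-9-borabicyclo[3.3.1]nonane | C1CC2CCCC(C1)B2CCC[C@H]1C(C)(C)[C@@H]2CC[C@@]1(C)O2
F3 | step 5 | 3-[(1R,2S,4S)-1,3,3-trimethyl-7-oxabicyclo[2.2.1]heptan-2-yl]propan-1-ol | OCCC[C@H]1C(C)(C)[C@@H]2CC[C@@]1(C)O2
F4 | step 5 | 3-[(1R,2S,4S)-1,3,3-trimethyl-7-oxabicyclo[2.2.1]heptan-2-yl]propanal | O=CCC[C@H]1C(C)(C)[C@@H]2CC[C@@]1(C)O2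
F5 | step 4 | (1S,3S,6R)-2,2,6-trimethyl-7-oxabicyclo[4.1.0]heptan-3-ol (epoxide syn to OH) | C[C@@]12CC[C@H](O)C(C)(C)[C@@H]1O2
F6 | step 4 | (1R,2S,4S)-1,3,3-trimethyl-7-oxabicyclo[2.2.1]heptan-2-ol (exo alcohol) | O[C@H]1C(C)(C)[C@@H]2CC[C@@]1(C)O2
F7 | step 4 | O-phenyl O-[(1R,2S,4S)-1,3,3-trimethyl-7-oxabicyclo[2.2.1]heptan-2-yl] thionocarbonate | S=C(Oc1ccccc1)O[C@H]1C(C)(C)[C@@H]2CC[C@@]1(C)O2
F8 | step 7 | (1R,2S,4S)-2-[(3E)-4-iodo-3-methylbut-3-en-1-yl]-1,3,3-trimethyl-7-oxabicyclo[2.2.1]heptane | C/C(=C\I)CC[C@H]1C(C)(C)[C@@H]2CC[C@@]1(C)O2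
F9 | step 7 | [2-methoxy-5-(methoxycarbonyl)benzyl]zinc bromide | COC(=O)c1ccc(OC)c(C[Zn]Br)c1
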